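Retrosynthesis: the MOM ether and the C4 ketone of the target go back to a 7‑O‑MOM flavan‑4‑ol, and ring C is then cut at the aryl ether bond O1–C8a, giving an open‑chain anti‑1,3‑diol with bromine on ring A at the future C8a.
Enabling feature: ring C is a benzo‑fused pyranone whose O1 sits on the aromatic carbon C8a of ring A, so cutting this aryl–oxygen bond (not O1–C2) leaves C2 as an open‑chain benzylic carbinol whose C–O bond is never broken.
Further cuts: both carbinols back to a 1,3‑diketone; C2–C3 (crossed Claisen condensation of a ring A methyl ketone with a ring B methyl ester); C8–prenyl (metalation between Br and OMOM); on ring B the chromene bonds O1′–C2′ and C4′–C4a′ (aryl propargyl ether rearrangement) and C8′–prenyl (phenoxide C‑alkylation).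
Forward order: the chromene ring on ring B forms first (step 3), the two aryl units are joined through the three‑carbon chain (step 8), and ring C closes last (step 10).
Stereochemistry: C2 (S) is set by catalyst‑controlled transfer hydrogenation of the diketone with RuCl[(S,S)‑TsDPEN](p‑cymene) (step 9) and carried unchanged to the target; the C4 carbinol formed with it is oxidised away in step 11.

Key step: step 10

Remark on the chemistry: flavanone numbering is used (O1, C2–C4, C4a, C5–C8, C8a; ring A is the benzo ring, ring C the pyranone ring, ring B the chromene unit on C2, with primed numbers); compounds 1, 2, 5 and 9 are taken as purchasable; TsDPEN is N‑(p‑toluenesulfonyl)‑1,2‑diphenylethylenediamine.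

Step 1
Reactants: 1 methyl 4‑hydroxybenzoate; 2 1‑bromo‑3‑methylbut‑2‑ene (prenyl bromide)
Product: 4 methyl 4‑hydroxy‑3‑(3‑methylbut‑2‑en‑1‑yl)benzoate, via sodium phenoxide 3 (not isolated)
Conditions: NaH, toluene, rt; then 2, rt → 50 °C
Reagents that add atoms: none
Why: Ortho C‑alkylation of a sodium phenoxide in a non‑polar medium (phenoxide C‑allylation): the tight ion pair reacts at the ring carbon next to oxygen, the para position is blocked by the ester and the two ortho positions are equivalent, so a single C‑prenyl constitution is expected.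

Step 2
Reactants: 4 methyl 4‑hydroxy‑3‑(3‑methylbut‑2‑en‑1‑yl)benzoate; 5 3‑chloro‑3‑methylbut‑1‑yne
Product: 6 methyl 4‑[(2‑methylbut‑3‑yn‑2‑yl)oxy]‑3‑(3‑methylbut‑2‑en‑1‑yl)benzoate
Conditions: K2CO3, KI (cat.), CuI (cat.), acetone, reflux
Reagents that add atoms: none
Why: Williamson‑type O‑alkylation of the phenol with the tertiary propargylic chloride, assisted by catalytic CuI through copper acetylide activation of the chloride, should give the aryl 1,1‑dimethylpropargyl ether.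

Step 3
Reactants: 6 methyl 4‑[(2‑methylbut‑3‑yn‑2‑yl)oxy]‑3‑(3‑methylbut‑2‑en‑1‑yl)benzoate
Product: 8 methyl 2,2‑dimethyl‑8‑(3‑methylbut‑2‑en‑1‑yl)‑2H‑chromene‑6‑carboxylate, via allenylphenol 7 (not isolated)
Conditions: N,N‑diethylaniline, 190 °C
Reagents that add atoms: none
Why: Thermal aryl propargyl ether Claisen rearrangement to the only free ortho position, enolisation to allenylphenol 7, 1,5‑hydrogen shift and 6π oxa‑electrocyclisation of the resulting ortho‑quinone methide should close the 2,2‑dimethyl‑2H‑chromene ring, with no stereocenter formed.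

Step 4
Reactants: 9 1‑(2‑bromo‑4‑hydroxyphenyl)ethan‑1‑one
Product: 10 3‑bromo‑4‑(2‑methyl‑1,3‑dioxolan‑2‑yl)phenol
Conditions: ethylene glycol, TsOH·H2O (cat.), toluene, reflux, Dean–Stark trap
Reagents that add atoms: ethylene glycol, OCCO
Why: Acid‑catalysed ketalisation with azeotropic removal of water turns the acetyl group into a dioxolane that tolerates the lithium amide and organocopper chemistry of step 6.

Step 5
Reactants: 10 3‑bromo‑4‑(2‑methyl‑1,3‑dioxolan‑2‑yl)phenol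
Product: 11 2‑[2‑bromo‑4‑(methoxymethoxy)phenyl]‑2‑methyl‑1,3‑dioxolane
Conditions: MOMCl, iPr2NEt, CH2Cl2, 0 °C → rt
Reagents that add atoms: chloromethyl methyl ether (MOMCl), COCCl
Why: O‑Alkylation of the phenol with MOMCl under amine base (MOM ether formation) protects the hydroxyl, leaves the acid‑labile ketal untouched and installs the group that directs the metalation of step 6.

Step 6
Reactants: 11 2‑[2‑bromo‑4‑(methoxymethoxy)phenyl]‑2‑methyl‑1,3‑dioxolane; 2 1‑bromo‑3‑methylbut‑2‑ene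
Product: 14 2‑[2‑bromo‑4‑(methoxymethoxy)‑3‑(3‑methylbut‑2‑en‑1‑yl)phenyl]‑2‑methyl‑1,3‑dioxolane, via aryllithium 12 (not isolated), via arylcopper 13 (not isolated)
Conditions: LiN(iPr)2, THF, −78 °C; CuBr·SMe2, −78 °C; then 2, −78 → 0 °C
Reagents that add atoms: none
Why: Directed ortho‑metalation: LiN(iPr)2, which does not undergo bromine–lithium exchange, should remove the ring proton flanked by Br and the chelating MOM ether, and after transmetalation to copper the aryl group should displace bromide at the unhindered CH2 terminus of 2 (SN2 allylation).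

Step 7
Reactants: 14 2‑[2‑bromo‑4‑(methoxymethoxy)‑3‑(3‑methylbut‑2‑en‑1‑yl)phenyl]‑2‑methyl‑1,3‑dioxolane
Product: 15 1‑[2‑bromo‑4‑(methoxymethoxy)‑3‑(3‑methylbut‑2‑en‑1‑yl)phenyl]ethan‑1‑one
Conditions: PPTS (cat.), acetone/H2O, rt → 40 °C
Reagents that add atoms: water, O
Why: Mild acid‑catalysed ketal hydrolysis in wet acetone should release the methyl ketone, while the aryl MOM ether, which needs stronger acid, and the prenyl group remain.

Step 8
Reactants: 15 1‑[2‑bromo‑4‑(methoxymethoxy)‑3‑(3‑methylbut‑2‑en‑1‑yl)phenyl]ethan‑1‑one; 8 methyl 2,2‑dimethyl‑8‑(3‑methylbut‑2‑en‑1‑yl)‑2H‑chromene‑6‑carboxylate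
Product: 17 1‑[2‑bromo‑4‑(methoxymethoxy)‑3‑(3‑methylbut‑2‑en‑1‑yl)phenyl]‑3‑[2,2‑dimethyl‑8‑(3‑methylbut‑2‑en‑1‑yl)‑2H‑chromen‑6‑yl]propane‑1,3‑dione, via sodium enolate 16 (not isolated)
Conditions: NaH, THF, 0 → 60 °C; aqueous work‑up
Reagents that add atoms: none
Why: Crossed Claisen condensation: enolate 16 of the methyl ketone acylates at carbon with the non‑enolisable ester 8, and deprotonation of the resulting 1,3‑diketone drives the equilibrium, forming the C2–C3 bond of the later ring C.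

Step 9
Reactants: 17 1‑[2‑bromo‑4‑(methoxymethoxy)‑3‑(3‑methylbut‑2‑en‑1‑yl)phenyl]‑3‑[2,2‑dimethyl‑8‑(3‑methylbut‑2‑en‑1‑yl)‑2H‑chromen‑6‑yl]propane‑1,3‑dione
Product: 19 (1S,3S)‑1‑[2‑bromo‑4‑(methoxymethoxy)‑3‑(3‑methylbut‑2‑en‑1‑yl)phenyl]‑3‑[2,2‑dimethyl‑8‑(3‑methylbut‑2‑en‑1‑yl)‑2H‑chromen‑6‑yl]propane‑1,3‑diol, via hydroxy ketone 18 (not isolated)
Conditions: RuCl[(S,S)‑TsDPEN](p‑cymene) (cat.), HCO2H/Et3N (5:2), DMF, 40 °C
Reagents that add atoms: none
Why: Noyori asymmetric transfer hydrogenation: the ruthenium hydride of the (S,S)‑TsDPEN complex reduces each aryl ketone on the face that gives the S carbinol (catalyst control, as for acetophenone‑type ketones), so the 3S centre (later C2) and the 1S centre (later C4, removed in step 11) should arise as the anti diol, while the alkenes, the aryl bromide and the MOM ether are not affected.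

Step 10
Reactants: 19 (1S,3S)‑1‑[2‑bromo‑4‑(methoxymethoxy)‑3‑(3‑methylbut‑2‑en‑1‑yl)phenyl]‑3‑[2,2‑dimethyl‑8‑(3‑methylbut‑2‑en‑1‑yl)‑2H‑chromen‑6‑yl]propane‑1,3‑diol
Product: 20 (2S,4S)‑2‑[2,2‑dimethyl‑8‑(3‑methylbut‑2‑en‑1‑yl)‑2H‑chromen‑6‑yl]‑7‑(methoxymethoxy)‑8‑(3‑methylbut‑2‑en‑1‑yl)‑3,4‑dihydro‑2H‑chromen‑4‑ol
Conditions: CuI (cat.), 3,4,7,8‑tetramethyl‑1,10‑phenanthroline, Cs2CO3, toluene, 110 °C, argon
Reagents that add atoms: none
Why: Cs2CO3 deprotonates the chain hydroxyl next to ring B (the future O1), the alkoxide coordinates the phenanthroline‑bound monovalent copper, the ring A C–Br bond then adds to the metal, and reductive elimination from the resulting aryl alkoxide complex of formally trivalent copper forms the O1–C8a bond. The closest known reaction is the Ullmann‑type intramolecular O‑arylation of secondary alcohols by aryl bromides that is used to make chromans and flavans. Ring C closes as a six‑membered ring in the exo mode, the tethered oxygen attacking the aromatic carbon while the departing bromide lies outside the new ring. No stereocenter is created: the carbinol C–O bond at C2 takes no part, so the 2S centre from step 9 is carried over with retention and C4 stays S, which makes the product the 2,4‑cis flavan‑4‑ol. The step needs selection between two hydroxyls and tolerance of a bromide with two ortho substituents; the first follows from ring size, since the C4 hydroxyl could close only a four‑membered ring, and the second is served by the intramolecular setting and the small copper centre, while keeping C4 as a carbinol removes any acidic C3 proton and with it base‑induced ring opening or epimerisation.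

Step 11
Reactants: 20 (2S,4S)‑2‑[2,2‑dimethyl‑8‑(3‑methylbut‑2‑en‑1‑yl)‑2H‑chromen‑6‑yl]‑7‑(methoxymethoxy)‑8‑(3‑methylbut‑2‑en‑1‑yl)‑3,4‑dihydro‑2H‑chromen‑4‑ol
Product: 21 (2S)‑2‑[2,2‑dimethyl‑8‑(3‑methylbut‑2‑en‑1‑yl)‑2H‑chromen‑6‑yl]‑7‑(methoxymethoxy)‑8‑(3‑methylbut‑2‑en‑1‑yl)‑2,3‑dihydro‑4H‑chromen‑4‑one
Conditions: MnO2 (activated, excess), CH2Cl2, rt
Reagents that add atoms: none
Why: Oxidation of an electron‑rich benzylic alcohol on the surface of activated MnO2 under neutral conditions should give the chromanone without exposing the new β‑aryloxy ketone to base, so C2 is not epimerised; the C4 stereocenter disappears here.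

Step 12
Reactants: 21 (2S)‑2‑[2,2‑dimethyl‑8‑(3‑methylbut‑2‑en‑1‑yl)‑2H‑chromen‑6‑yl]‑7‑(methoxymethoxy)‑8‑(3‑methylbut‑2‑en‑1‑yl)‑2,3‑dihydro‑4H‑chromen‑4‑one
Product: 22 (2S)‑2‑[2,2‑dimethyl‑8‑(3‑methylbut‑2‑en‑1‑yl)‑2H‑chromen‑6‑yl]‑7‑hydroxy‑8‑(3‑methylbut‑2‑en‑1‑yl)‑2,3‑dihydro‑4H‑chromen‑4‑one (CNP0110366.1)
Conditions: 3 M aq. HCl, MeOH, rt
Reagents that add atoms: none
Why: Acid‑catalysed methanolysis of the MOM acetal (MOM ether cleavage) frees the 7‑hydroxyl, and dilute acid at room temperature is chosen so that the prenyl groups, the chromene and the C2 centre should stay intact.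

Compound list
1 | methyl 4‑hydroxybenzoate | COC(=O)c1ccc(O)cc1 | starting material
2 | 1‑bromo‑3‑methylbut‑2‑ene (prenyl bromide) | CC(C)=CCBr | starting material
3 | sodium 4‑(methoxycarbonyl)phenolate | COC(=O)c1ccc([O-])cc1.[Na+] | intermediate
4 | methyl 4‑hydroxy‑3‑(3‑methylbut‑2‑en‑1‑yl)benzoate | COC(=O)c1ccc(O)c(CC=C(C)C)c1 | intermediate
5 | 3‑chloro‑3‑methylbut‑1‑yne | CC(C)(Cl)C#C | starting material
6 | methyl 4‑[(2‑methylbut‑3‑yn‑2‑yl)oxy]‑3‑(3‑methylbut‑2‑en‑1‑yl)benzoate | COC(=O)c1ccc(OC(C)(C)C#C)c(CC=C(C)C)c1 | intermediate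
7 | methyl 4‑hydroxy‑3‑(3‑methylbuta‑1,2‑dien‑1‑yl)‑5‑(3‑methylbut‑2‑en‑1‑yl)benzoate | COC(=O)c1cc(CC=C(C)C)c(O)c(C=C=C(C)C)c1 | intermediate
8 | methyl 2,2‑dimethyl‑8‑(3‑methylbut‑2‑en‑1‑yl)‑2H‑chromene‑6‑carboxylate | CC(C)=CCc1cc(C(=O)OC)cc2c1OC(C)(C)C=C2 | intermediate
9 | 1‑(2‑bromo‑4‑hydroxyphenyl)ethan‑1‑one | CC(=O)c1ccc(O)cc1Br | starting material
10 | 3‑bromo‑4‑(2‑methyl‑1,3‑dioxolan‑2‑yl)phenol | CC1(OCCO1)c2ccc(O)cc2Br | intermediate
11 | 2‑[2‑bromo‑4‑(methoxymethoxy)phenyl]‑2‑methyl‑1,3‑dioxolane | CC1(OCCO1)c2ccc(OCOC)cc2Br | intermediate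
12 | [2‑bromo‑6‑(methoxymethoxy)‑3‑(2‑methyl‑1,3‑dioxolan‑2‑yl)phenyl]lithium | [Li]c1c(OCOC)ccc(c1Br)C2(C)OCCO2 | intermediate
13 | [2‑bromo‑6‑(methoxymethoxy)‑3‑(2‑methyl‑1,3‑dioxolan‑2‑yl)phenyl]copper | [Cu]c1c(OCOC)ccc(c1Br)C2(C)OCCO2 | intermediate
14 | 2‑[2‑bromo‑4‑(methoxymethoxy)‑3‑(3‑methylbut‑2‑en‑1‑yl)phenyl]‑2‑methyl‑1,3‑dioxolane | CC1(OCCO1)c2ccc(OCOC)c(CC=C(C)C)c2Br | intermediate
15 | 1‑[2‑bromo‑4‑(methoxymethoxy)‑3‑(3‑methylbut‑2‑en‑1‑yl)phenyl]ethan‑1‑one | CC(=O)c1ccc(OCOC)c(CC=C(C)C)c1Br | intermediate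
16 | sodium 1‑[2‑bromo‑4‑(methoxymethoxy)‑3‑(3‑methylbut‑2‑en‑1‑yl)phenyl]ethen‑1‑olate | [Na+].[O-]C(=C)c1ccc(OCOC)c(CC=C(C)C)c1Br | intermediate
17 | 1‑[2‑bromo‑4‑(methoxymethoxy)‑3‑(3‑methylbut‑2‑en‑1‑yl)phenyl]‑3‑[2,2‑dimethyl‑8‑(3‑methylbut‑2‑en‑1‑yl)‑2H‑chromen‑6‑yl]propane‑1,3‑dione | CC(C)=CCc1cc(C(=O)CC(=O)c3ccc(OCOC)c(CC=C(C)C)c3Br)cc2c1OC(C)(C)C=C2 | intermediate
18 | (3S)‑1‑[2‑bromo‑4‑(methoxymethoxy)‑3‑(3‑methylbut‑2‑en‑1‑yl)phenyl]‑3‑[2,2‑dimethyl‑8‑(3‑methylbut‑2‑en‑1‑yl)‑2H‑chromen‑6‑yl]‑3‑hydroxypropan‑1‑one | CC(C)=CCc1cc([C@@H](O)CC(=O)c3ccc(OCOC)c(CC=C(C)C)c3Br)cc2c1OC(C)(C)C=C2 | intermediate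
19 | (1S,3S)‑1‑[2‑bromo‑4‑(methoxymethoxy)‑3‑(3‑methylbut‑2‑en‑1‑yl)phenyl]‑3‑[2,2‑dimethyl‑8‑(3‑methylbut‑2‑en‑1‑yl)‑2H‑chromen‑6‑yl]propane‑1,3‑diol | CC(C)=CCc1cc([C@@H](O)C[C@H](O)c3ccc(OCOC)c(CC=C(C)C)c3Br)cc2c1OC(C)(C)C=C2 | intermediate
20 | (2S,4S)‑2‑[2,2‑dimethyl‑8‑(3‑methylbut‑2‑en‑1‑yl)‑2H‑chromen‑6‑yl]‑7‑(methoxymethoxy)‑8‑(3‑methylbut‑2‑en‑1‑yl)‑3,4‑dihydro‑2H‑chromen‑4‑ol | CC(C)=CCc1cc([C@@H]2C[C@H](O)c3ccc(OCOC)c(CC=C(C)C)c3O2)cc2c1OC(C)(C)C=C2 | intermediate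
21 | (2S)‑2‑[2,2‑dimethyl‑8‑(3‑methylbut‑2‑en‑1‑yl)‑2H‑chromen‑6‑yl]‑7‑(methoxymethoxy)‑8‑(3‑methylbut‑2‑en‑1‑yl)‑2,3‑dihydro‑4H‑chromen‑4‑one | CC(C)=CCc1cc([C@@H]2CC(=O)c3ccc(OCOC)c(CC=C(C)C)c3O2)cc2c1OC(C)(C)C=C2 | intermediate
22 | (2S)‑2‑[2,2‑dimethyl‑8‑(3‑methylbut‑2‑en‑1‑yl)‑2H‑chromen‑6‑yl]‑7‑hydroxy‑8‑(3‑methylbut‑2‑en‑1‑yl)‑2,3‑dihydro‑4H‑chromen‑4‑one | CC(C)=CCc1cc([C@@H]2CC(=O)c3ccc(O)c(CC=C(C)C)c3O2)cc2c1OC(C)(C)C=C2 | target

Total step count: 12. Longest linear sequence: 9 steps (steps 4–12, from 9 to 22); the ring B branch (steps 1–3) joins at step 8.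

Steps most likely to fail

Step 10. Insertion of copper into the C–Br bond may be slow, because the bromide is flanked by the chain‑bearing carbon and the prenyl‑bearing carbon; protodebromination or β‑hydride loss from the copper alkoxide could then take over. The fallback closes ring C before the C8 prenyl group is introduced, so that the bromide has only one ortho substituent. It sets out from 9:
- MOMCl/iPr2NEt should give 1‑[2‑bromo‑4‑(methoxymethoxy)phenyl]ethan‑1‑one F1.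
- NaH in THF converts this into sodium 1‑[2‑bromo‑4‑(methoxymethoxy)phenyl]ethen‑1‑olate F2, which is acylated by ester 8 to 1‑[2‑bromo‑4‑(methoxymethoxy)phenyl]‑3‑[2,2‑dimethyl‑8‑(3‑methylbut‑2‑en‑1‑yl)‑2H‑chromen‑6‑yl]propane‑1,3‑dione F3.
- Transfer hydrogenation under the conditions of step 9 should lead through (3S)‑1‑[2‑bromo‑4‑(methoxymethoxy)phenyl]‑3‑[2,2‑dimethyl‑8‑(3‑methylbut‑2‑en‑1‑yl)‑2H‑chromen‑6‑yl]‑3‑hydroxypropan‑1‑one F4 to (1S,3S)‑1‑[2‑bromo‑4‑(methoxymethoxy)phenyl]‑3‑[2,2‑dimethyl‑8‑(3‑methylbut‑2‑en‑1‑yl)‑2H‑chromen‑6‑yl]propane‑1,3‑diol F5.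
- The CuI/phenanthroline/Cs2CO3 closure, now on an ordinary ortho‑monosubstituted bromide, should give (2S,4S)‑2‑[2,2‑dimethyl‑8‑(3‑methylbut‑2‑en‑1‑yl)‑2H‑chromen‑6‑yl]‑7‑(methoxymethoxy)‑3,4‑dihydro‑2H‑chromen‑4‑ol F6.
- n‑BuLi (2.2 equiv, THF, −78 → 0 °C) should remove the hydroxyl proton and then the C8 proton, which lies between O1 and the MOM ether, to give lithium (2S,4S)‑2‑[2,2‑dimethyl‑8‑(3‑methylbut‑2‑en‑1‑yl)‑2H‑chromen‑6‑yl]‑8‑lithio‑7‑(methoxymethoxy)‑3,4‑dihydro‑2H‑chromen‑4‑olate F7.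
- CuI (cat.) and prenyl bromide 2 then deliver 20, where the route is rejoined before step 11.

Step 6. The ortho‑bromoaryllithium may lose LiBr to an aryne or let bromine migrate before it is trapped, and the copper reagent may attack prenyl bromide at its tertiary terminus. The fallback brings in the C3 side chain without an aryl anion, by aromatic Claisen rearrangement and olefin cross‑metathesis. It sets out from 9:
- Allyl bromide/K2CO3 in acetone should give 1‑[2‑bromo‑4‑(prop‑2‑en‑1‑yloxy)phenyl]ethan‑1‑one F8.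
- Heating in N,N‑diethylaniline at 190 °C should shift the allyl group to carbon and give 1‑[2‑bromo‑4‑hydroxy‑3‑(prop‑2‑en‑1‑yl)phenyl]ethan‑1‑one F9. Migration towards the position next to the electron‑withdrawing bromine is expected to be favoured, and the C5 isomer is to be removed by chromatography.
- MOMCl/iPr2NEt gives 1‑[2‑bromo‑4‑(methoxymethoxy)‑3‑(prop‑2‑en‑1‑yl)phenyl]ethan‑1‑one F10.
- Cross‑metathesis with 2‑methylbut‑2‑ene (second‑generation Grubbs catalyst, CH2Cl2, 40 °C) converts the allyl into the prenyl group and gives 15, where the route is rejoined; steps 4, 5 and 7 are then not needed.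

Step 9. Hydride transfer may stall after the first reduction, at the hindered carbonyl next to the bromine, or proceed there with poor facial control. The fallback runs the reduction in two stages with different control elements. It sets out from 17: the transfer hydrogenation is stopped at hydroxy ketone 18, which is isolated. Me4NBH(OAc)3 in MeCN/AcOH at −30 °C (Evans–Saksena reduction) then delivers hydride intramolecularly from boron bound to the 3‑hydroxyl and should give the anti diol 19, where the route is rejoined. No compound outside the compound list is made (F0).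

Further compounds
F1 | step 10 | 1‑[2‑bromo‑4‑(methoxymethoxy)phenyl]ethan‑1‑one | CC(=O)c1ccc(OCOC)cc1Br
F2 | step 10 | sodium 1‑[2‑bromo‑4‑(methoxymethoxy)phenyl]ethen‑1‑olate | [Na+].[O-]C(=C)c1ccc(OCOC)cc1Br
F3 | step 10 | 1‑[2‑bromo‑4‑(methoxymethoxy)phenyl]‑3‑[2,2‑dimethyl‑8‑(3‑methylbut‑2‑en‑1‑yl)‑2H‑chromen‑6‑yl]propane‑1,3‑dione | CC(C)=CCc1cc(C(=O)CC(=O)c3ccc(OCOC)cc3Br)cc2c1OC(C)(C)C=C2
F4 | step 10 | (3S)‑1‑[2‑bromo‑4‑(methoxymethoxy)phenyl]‑3‑[2,2‑dimethyl‑8‑(3‑methylbut‑2‑en‑1‑yl)‑2H‑chromen‑6‑yl]‑3‑hydroxypropan‑1‑one | CC(C)=CCc1cc([C@@H](O)CC(=O)c3ccc(OCOC)cc3Br)cc2c1OC(C)(C)C=C2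
F5 | step 10 | (1S,3S)‑1‑[2‑bromo‑4‑(methoxymethoxy)phenyl]‑3‑[2,2‑dimethyl‑8‑(3‑methylbut‑2‑en‑1‑yl)‑2H‑chromen‑6‑yl]propane‑1,3‑diol | CC(C)=CCc1cc([C@@H](O)C[C@H](O)c3ccc(OCOC)cc3Br)cc2c1OC(C)(C)C=C2
F6 | step 10 | (2S,4S)‑2‑[2,2‑dimethyl‑8‑(3‑methylbut‑2‑en‑1‑yl)‑2H‑chromen‑6‑yl]‑7‑(methoxymethoxy)‑3,4‑dihydro‑2H‑chromen‑4‑ol | CC(C)=CCc1cc([C@@H]2C[C@H](O)c3ccc(OCOC)cc3O2)cc2c1OC(C)(C)C=C2
F7 | step 10 | lithium (2S,4S)‑2‑[2,2‑dimethyl‑8‑(3‑methylbut‑2‑en‑1‑yl)‑2H‑chromen‑6‑yl]‑8‑lithio‑7‑(methoxymethoxy)‑3,4‑dihydro‑2H‑chromen‑4‑olate | CC(C)=CCc1cc([C@@H]2C[C@H](O[Li])c3ccc(OCOC)c([Li])c3O2)cc2c1OC(C)(C)C=C2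
F8 | step 6 | 1‑[2‑bromo‑4‑(prop‑2‑en‑1‑yloxy)phenyl]ethan‑1‑one | CC(=O)c1ccc(OCC=C)cc1Br
F9 | step 6 | 1‑[2‑bromo‑4‑hydroxy‑3‑(prop‑2‑en‑1‑yl)phenyl]ethan‑1‑one | CC(=O)c1ccc(O)c(CC=C)c1Br
F10 | step 6 | 1‑[2‑bromo‑4‑(methoxymethoxy)‑3‑(prop‑2‑en‑1‑yl)phenyl]ethan‑1‑one | CC(=O)c1ccc(OCOC)c(CC=C)c1Br
F0 | step 9 | none | none
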